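**Plan**
- Retrosynthetic cuts: first the palmitate C(=O)–O bond; then, in ring B, the bond between the ester-bearing carbon and the aryloxy-bearing carbon and the bond between the neighbouring ring CH and the methyl-bearing carbon; last the O–C(sp) bond of the aryl ethynyl ether that results.
- Enabling feature: ring B is a methyl 2-aryloxy-6-hydroxy-4-methylbenzoate. Its C1 (CO2Me), C6 (OH), C5 (H) and C4 (CH3) are C3, C4, C5 and C6 of a 3-carbomethoxy-4-alkoxy-6-methyl-2-pyrone; C2 and C3 are the two carbons of an ethynyl ether whose oxygen already carries ring A.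
- Forward order: ring A is present in 2-hydroxy-5-methoxybenzaldehyde and is taken to the ethynyl ether (steps 1–7); the pyrone is made in steps 8–9; ring B, the only ring formed, arises in step 10 by [4+2] cycloaddition and loss of CO2; steps 11–13 exchange the silyl ether for the palmitate and free both phenols.
- Stereochemistry: the target has no stereocentre and no stereogenic double bond, so nothing is set; the E-dichlorovinyl ether and the bridgeheads of the bicyclic adduct are transient.

Key step: step 10

Remark: the structure given is achiral, so no enantiocontrol is needed; compounds 1, 11, 12 and 20 and all reagents are taken as commercial.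

**Route**

Step 1
Reactants: 1 2-hydroxy-5-methoxybenzaldehyde
Product: 2 3-bromo-2-hydroxy-5-methoxybenzaldehyde
Conditions: Br2 (1.05 equiv), NaOAc, AcOH, rt
Reagents that add atoms: bromine, BrBr
Why: Electrophilic aromatic bromination should go to C3, the only free position ortho to the phenol (its para position carries OMe) and also meta to the formyl group, with acetate buffering the HBr.

Step 2
Reactants: 2 3-bromo-2-hydroxy-5-methoxybenzaldehyde
Product: 3 2,3-dihydroxy-5-methoxybenzaldehyde
Conditions: aq NaOH, Cu powder (cat.), N2, reflux; then HCl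
Reagents that add atoms: sodium hydroxide, [Na+].[OH-]
Why: Copper-mediated Ullmann-type hydroxylation of an o-bromophenoxide in hot aqueous alkali, the reaction type long used to turn 5-bromovanillin into 5-hydroxyvanillin; the phenoxide protects the aldehyde from Cannizzaro disproportionation and exclusion of air protects the catechol.

Step 3
Reactants: 3 2,3-dihydroxy-5-methoxybenzaldehyde
Product: 4 2-hydroxy-5-methoxy-3-(methoxymethoxy)benzaldehyde
Conditions: NaH (2.2 equiv), DMF, 0 °C; MOMCl (1.0 equiv), 0 °C → rt; dilute HCl work-up
Reagents that add atoms: chloromethyl methyl ether, COCCl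
Why: Williamson-type mono-alkylation of the catecholate dianion, in which the C3 phenoxide (meta to the formyl group, neither conjugated nor chelated) is far more nucleophilic than the C2 phenoxide delocalised into the ortho aldehyde, as known for 2,3-dihydroxybenzaldehyde dianions.

Step 4
Reactants: 4 2-hydroxy-5-methoxy-3-(methoxymethoxy)benzaldehyde
Product: 5 2-{[(E)-1,2-dichloroethenyl]oxy}-5-methoxy-3-(methoxymethoxy)benzaldehyde
Conditions: Cl2C=CHCl (2 equiv), K2CO3, DMF, 70 °C
Reagents that add atoms: trichloroethylene, ClC=C(Cl)Cl
Why: Nucleophilic vinylation of a phenol: carbonate generates dichloroacetylene from trichloroethylene and the phenoxide adds to it in anti fashion to give the (E)-1,2-dichlorovinyl ether, while the aldehyde and the acetal are inert to K2CO3 in DMF.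

Step 5
Reactants: 5 2-{[(E)-1,2-dichloroethenyl]oxy}-5-methoxy-3-(methoxymethoxy)benzaldehyde
Product: 6 (2-{[(E)-1,2-dichloroethenyl]oxy}-5-methoxy-3-(methoxymethoxy)phenyl)methanol
Conditions: NaBH4, MeOH–THF, 0 °C
Reagents that add atoms: none
Why: Chemoselective borohydride reduction of the aldehyde, to which the dichlorovinyl ether and the MOM acetal do not respond.

Step 6
Reactants: 6 (2-{[(E)-1,2-dichloroethenyl]oxy}-5-methoxy-3-(methoxymethoxy)phenyl)methanol
Product: 7 tert-butyl[(2-{[(E)-1,2-dichloroethenyl]oxy}-5-methoxy-3-(methoxymethoxy)phenyl)methoxy]dimethylsilane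
Conditions: TBSCl, imidazole, DMF, rt
Reagents that add atoms: tert-butyldimethylsilyl chloride, CC(C)(C)[Si](C)(C)Cl
Why: Imidazole-promoted silylation of the unhindered primary alcohol, which masks the hydroxyl before the organolithium step.

Step 7
Reactants: 7 tert-butyl[(2-{[(E)-1,2-dichloroethenyl]oxy}-5-methoxy-3-(methoxymethoxy)phenyl)methoxy]dimethylsilane
Product: 10 tert-butyl{[2-(ethynyloxy)-5-methoxy-3-(methoxymethoxy)phenyl]methoxy}dimethylsilane, via chloroethynyl ether 8 (not isolated), via lithium aryloxyacetylide 9 (not isolated)
Conditions: n-BuLi (2.3 equiv), THF, −78 → −40 °C; H2O, −78 °C; filtered through basic alumina and used at once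
Reagents that add atoms: none
Why: The established dichlorovinyl-ether route to ynol ethers, in which one equivalent of n-BuLi effects dehydrochlorination to the chloroalkyne and the second effects chlorine–lithium exchange to the acetylide that is protonated cold; elimination should be much faster than acetal-directed ring lithiation at −78 °C and the silyl ether is inert.

Step 8
Reactants: 11 dimethyl malonate, 12 2,2,6-trimethyl-4H-1,3-dioxin-4-one
Product: 15 methyl 4-hydroxy-6-methyl-2-oxo-2H-pyran-3-carboxylate, via acetylketene 13 (not isolated), via dimethyl (3-oxobutanoyl)malonate 14 (not isolated)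
Conditions: NaH (1.05 equiv), toluene, rt; then 12, 110 °C; 1 M HCl
Reagents that add atoms: none
Why: Acylketene trapping followed by lactonisation, the dioxinone counterpart of the classical diketene–malonate pyrone synthesis: heat releases acetylketene by retro-[4+2] loss of acetone, sodium dimethyl malonate is C-acylated, and the enolate oxygen of the tricarbonyl compound closes onto one malonate ester with loss of methoxide.

Step 9
Reactants: 15 methyl 4-hydroxy-6-methyl-2-oxo-2H-pyran-3-carboxylate
Product: 16 methyl 4-(methoxymethoxy)-6-methyl-2-oxo-2H-pyran-3-carboxylate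
Conditions: MOMCl, i-Pr2NEt, CH2Cl2, 0 °C
Reagents that add atoms: chloromethyl methyl ether, COCCl
Why: Williamson-type O-alkylation of the acidic vinylogous carboxylic acid with a hindered amine base; C3 is fully substituted, so only oxygen can be alkylated, and the 4-oxygen carries most of the anionic charge.

Step 10
Reactants: 10 tert-butyl{[2-(ethynyloxy)-5-methoxy-3-(methoxymethoxy)phenyl]methoxy}dimethylsilane, 16 methyl 4-(methoxymethoxy)-6-methyl-2-oxo-2H-pyran-3-carboxylate
Product: 18 methyl 2-{2-[(tert-butyldimethylsilyloxy)methyl]-4-methoxy-6-(methoxymethoxy)phenoxy}-6-(methoxymethoxy)-4-methylbenzoate, via bicyclic lactone 17 (not isolated)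
Conditions: 16 (1.5 equiv), Eu(fod)3 (10 mol %), toluene, 60 → 90 °C, sealed tube
Reagents that add atoms: none
Why: The electron-rich aryl ethynyl ether and the pyrone, whose C3=C4–C5=C6 diene is made electron-poor by the C3 ester and the lactone carbonyl and further by Eu(III) chelation of these two carbonyls, should combine in an asynchronous inverse-electron-demand [4+2] cycloaddition to the bridged lactone 17, which then expels CO2 in a retro-[4+2] step driven by aromatisation. The closest known reaction type is the Diels–Alder/decarboxylation of 3-carbomethoxy-2-pyrones with ynamines, ketene acetals and vinyl ethers, including its lanthanide-catalysed variant. Ring B is closed as the six-membered carbocycle of an intermolecular cycloaddition in which both new σ-bonds (aryloxy carbon to C3, alkyne CH to C6) form in one operation, so no separate cyclisation mode has to be chosen. The two bridgehead stereocentres of 17 form as a racemate and disappear with the CO2 bridge, so nothing has to be controlled. The step needs regioselectivity, which polarisation should supply: the nucleophilic terminal carbon of the ynol ether attacks C6, the position vinylogously activated by both carbonyls, and the oxygen-bearing carbon joins C3, placing the aryloxy group next to the ester. It also needs the cycloaddition to outrun self-reaction of the ynol ether, for which the pyrone is used in excess, the two ortho substituents shield the alkyne, and the catalyst keeps the temperature moderate against the tempering effect of the 4-alkoxy group.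

Step 11
Reactants: 18 methyl 2-{2-[(tert-butyldimethylsilyloxy)methyl]-4-methoxy-6-(methoxymethoxy)phenoxy}-6-(methoxymethoxy)-4-methylbenzoate
Product: 19 methyl 2-[2-(hydroxymethyl)-4-methoxy-6-(methoxymethoxy)phenoxy]-6-(methoxymethoxy)-4-methylbenzoate
Conditions: HF·pyridine, pyridine, THF, 0 °C → rt
Reagents that add atoms: none
Why: Fluoride-mediated desilylation of the primary TBS ether under pyridine-buffered, non-basic conditions, which should leave the aryl MOM acetals and the methyl ester untouched and avoid an alkoxide that could attack the neighbouring ester.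

Step 12
Reactants: 19 methyl 2-[2-(hydroxymethyl)-4-methoxy-6-(methoxymethoxy)phenoxy]-6-(methoxymethoxy)-4-methylbenzoate, 20 palmitic acid (hexadecanoic acid)
Product: 21 methyl 2-{2-[(hexadecanoyloxy)methyl]-4-methoxy-6-(methoxymethoxy)phenoxy}-6-(methoxymethoxy)-4-methylbenzoate
Conditions: DCC, DMAP (cat.), CH2Cl2, 0 °C → rt
Reagents that add atoms: none
Why: Steglich esterification of the only free hydroxyl group, a primary benzylic alcohol; both phenols are still masked, so no chemoselectivity is required.

Step 13
Reactants: 21 methyl 2-{2-[(hexadecanoyloxy)methyl]-4-methoxy-6-(methoxymethoxy)phenoxy}-6-(methoxymethoxy)-4-methylbenzoate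
Product: 22 betaethrin E, methyl 2-{2-[(hexadecanoyloxy)methyl]-6-hydroxy-4-methoxyphenoxy}-6-hydroxy-4-methylbenzoate
Conditions: ZnBr2, n-PrSH, CH2Cl2, 0 °C → rt
Reagents that add atoms: none
Why: Lewis acid–thiol cleavage of the two aryl MOM acetals, in which zinc bromide activates the acetal and the thiol traps the methoxymethyl cation as its monothioacetal, keeping formaldehyde equivalents off the electron-rich rings, while the methyl ester, the diaryl ether and the benzylic palmitate (no hydroxy or methoxy group ortho or para to its benzylic carbon) should be inert to these non-hydrolytic conditions.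

**Compound list**

1 | 2-hydroxy-5-methoxybenzaldehyde | COc1ccc(O)c(C=O)c1 | starting material
2 | 3-bromo-2-hydroxy-5-methoxybenzaldehyde | COc1cc(Br)c(O)c(C=O)c1 | intermediate
3 | 2,3-dihydroxy-5-methoxybenzaldehyde | COc1cc(O)c(O)c(C=O)c1 | intermediate
4 | 2-hydroxy-5-methoxy-3-(methoxymethoxy)benzaldehyde | COCOc1cc(OC)cc(C=O)c1O | intermediate
5 | 2-{[(E)-1,2-dichloroethenyl]oxy}-5-methoxy-3-(methoxymethoxy)benzaldehyde | COCOc1cc(OC)cc(C=O)c1O/C(Cl)=C\Cl | intermediate
6 | (2-{[(E)-1,2-dichloroethenyl]oxy}-5-methoxy-3-(methoxymethoxy)phenyl)methanol | COCOc1cc(OC)cc(CO)c1O/C(Cl)=C\Cl | intermediate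
7 | tert-butyl[(2-{[(E)-1,2-dichloroethenyl]oxy}-5-methoxy-3-(methoxymethoxy)phenyl)methoxy]dimethylsilane | COCOc1cc(OC)cc(CO[Si](C)(C)C(C)(C)C)c1O/C(Cl)=C\Cl | intermediate
8 | tert-butyl({2-[(chloroethynyl)oxy]-5-methoxy-3-(methoxymethoxy)phenyl}methoxy)dimethylsilane | COCOc1cc(OC)cc(CO[Si](C)(C)C(C)(C)C)c1OC#CCl | intermediate, not isolated
9 | lithium 2-{2-[(tert-butyldimethylsilyloxy)methyl]-4-methoxy-6-(methoxymethoxy)phenoxy}acetylide | COCOc1cc(OC)cc(CO[Si](C)(C)C(C)(C)C)c1OC#C[Li] | intermediate, not isolated
10 | tert-butyl{[2-(ethynyloxy)-5-methoxy-3-(methoxymethoxy)phenyl]methoxy}dimethylsilane | C#COc1c(CO[Si](C)(C)C(C)(C)C)cc(OC)cc1OCOC | intermediate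
11 | dimethyl malonate | COC(=O)CC(=O)OC | starting material
12 | 2,2,6-trimethyl-4H-1,3-dioxin-4-one | CC1=CC(=O)OC(C)(C)O1 | starting material
13 | acetylketene (but-1-ene-1,3-dione) | CC(=O)C=C=O | intermediate, not isolated
14 | dimethyl 2-(3-oxobutanoyl)propanedioate (present as its sodium enolate) | COC(=O)C(C(=O)CC(C)=O)C(=O)OC | intermediate, not isolated
15 | methyl 4-hydroxy-6-methyl-2-oxo-2H-pyran-3-carboxylate | COC(=O)C1=C(O)C=C(C)OC1=O | intermediate
16 | methyl 4-(methoxymethoxy)-6-methyl-2-oxo-2H-pyran-3-carboxylate | COC(=O)C1=C(OCOC)C=C(C)OC1=O | intermediate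
17 | methyl 8-{2-[(tert-butyldimethylsilyloxy)methyl]-4-methoxy-6-(methoxymethoxy)phenoxy}-5-(methoxymethoxy)-1-methyl-3-oxo-2-oxabicyclo[2.2.2]octa-5,7-diene-4-carboxylate (racemic) | CC12OC(=O)C(C(=O)OC)(C(OCOC)=C1)C(Oc3c(CO[Si](C)(C)C(C)(C)C)cc(OC)cc3OCOC)=C2 | intermediate, not isolated
18 | methyl 2-{2-[(tert-butyldimethylsilyloxy)methyl]-4-methoxy-6-(methoxymethoxy)phenoxy}-6-(methoxymethoxy)-4-methylbenzoate | COC(=O)c1c(OCOC)cc(C)cc1Oc1c(CO[Si](C)(C)C(C)(C)C)cc(OC)cc1OCOC | intermediate
19 | methyl 2-[2-(hydroxymethyl)-4-methoxy-6-(methoxymethoxy)phenoxy]-6-(methoxymethoxy)-4-methylbenzoate | COC(=O)c1c(OCOC)cc(C)cc1Oc1c(CO)cc(OC)cc1OCOC | intermediate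
20 | palmitic acid (hexadecanoic acid) | CCCCCCCCCCCCCCCC(=O)O | starting material
21 | methyl 2-{2-[(hexadecanoyloxy)methyl]-4-methoxy-6-(methoxymethoxy)phenoxy}-6-(methoxymethoxy)-4-methylbenzoate | CCCCCCCCCCCCCCCC(=O)OCc1cc(OC)cc(OCOC)c1Oc1cc(C)cc(OCOC)c1C(=O)OC | intermediate
22 | betaethrin E, methyl 2-{2-[(hexadecanoyloxy)methyl]-6-hydroxy-4-methoxyphenoxy}-6-hydroxy-4-methylbenzoate | CCCCCCCCCCCCCCCC(=O)OCc1cc(OC)cc(O)c1Oc1cc(C)cc(O)c1C(=O)OC | target

**Step count**

Total: 13 steps. Longest linear sequence: 11 steps (steps 1–7 and 10–13 from compound 1); the pyrone branch (steps 8–9) joins at step 10.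

**Steps most likely to fail**

1. Step 10. The cycloaddition may be too slow: the 4-alkoxy group feeds electron density into the diene and an aryl ynol ether is a weaker donor than an alkyl one, so oligomerisation or hydration of the alkyne could outrun ring formation. The fallback changes the disconnection: the diaryl ether bond is made by copper catalysis and ring B is brought in preformed. It sets out from phenol 4 and returns to the route at alcohol 19. 3-Bromo-5-methylphenol would be protected (MOMCl, i-Pr2NEt) as 1-bromo-3-(methoxymethoxy)-5-methylbenzene F1. Lithiation with LDA at −78 °C at the position between bromine and the acetal oxygen, then methyl chloroformate, would give methyl 2-bromo-6-(methoxymethoxy)-4-methylbenzoate F2. Ullmann ether coupling of F2 with 4 (CuI, picolinic acid, K3PO4, DMSO, 90 °C), helped by the ortho ester, would give methyl 2-[2-formyl-4-methoxy-6-(methoxymethoxy)phenoxy]-6-(methoxymethoxy)-4-methylbenzoate F3. NaBH4 reduction of its aldehyde would deliver 19, from which steps 12 and 13 follow unchanged.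

2. Step 7. The terminal aryl ethynyl ether may be lost during quench and isolation through hydration to the aryl acetate or through oligomerisation, and chlorine–lithium exchange may be incomplete. The fallback isolates a storable C-silyl alkyne and releases the terminal alkyne only just before use. It sets out from 7 and returns at 10. After the same n-BuLi treatment, acetylide 9 would be quenched with TMSCl to give tert-butyl{[5-methoxy-3-(methoxymethoxy)-2-{[(trimethylsilyl)ethynyl]oxy}phenyl]methoxy}dimethylsilane F4, which should tolerate chromatography and storage. TBAF in THF at −40 °C immediately before the cycloaddition would then release 10.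

3. Step 3. Alkylation may fail to discriminate between the two phenoxides or run on to the bis-acetal. The fallback protects both oxygens and relies on chelation to remove one acetal. It sets out from catechol 3 and returns at 4. Excess MOMCl with i-Pr2NEt would give 5-methoxy-2,3-bis(methoxymethoxy)benzaldehyde F5. MgBr2·OEt2 in ether–toluene would then cleave only the acetal ortho to the formyl group, which is activated by chelation of magnesium between the carbonyl and the acetal oxygen, giving 4.

**Further compounds**

F1 | step 10 | 1-bromo-3-(methoxymethoxy)-5-methylbenzene | COCOc1cc(C)cc(Br)c1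
F2 | step 10 | methyl 2-bromo-6-(methoxymethoxy)-4-methylbenzoate | COC(=O)c1c(Br)cc(C)cc1OCOC
F3 | step 10 | methyl 2-[2-formyl-4-methoxy-6-(methoxymethoxy)phenoxy]-6-(methoxymethoxy)-4-methylbenzoate | COC(=O)c1c(OCOC)cc(C)cc1Oc1c(C=O)cc(OC)cc1OCOC
F4 | step 7 | tert-butyl{[5-methoxy-3-(methoxymethoxy)-2-{[(trimethylsilyl)ethynyl]oxy}phenyl]methoxy}dimethylsilane | COCOc1cc(OC)cc(CO[Si](C)(C)C(C)(C)C)c1OC#C[Si](C)(C)C
F5 | step 3 | 5-methoxy-2,3-bis(methoxymethoxy)benzaldehyde | COCOc1cc(OC)cc(C=O)c1OCOC
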